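**Plan**
Retrosynthesis: the acetate C–O bond is cut first. Ring B (C1 aroyl, C2 OH, C3 H, C4 Me, C5 OMe, C6 CH2O) is then cut at C3–C4 and C1–C6 in one formal (3+3) step. The diene goes back to an aroylacetone (Claisen C–C bond) and the furanone to its enol (O–Me bond).
Enabling feature: C1–C2–C3 of ring B is a 2-acylphenol unit, that is, a masked 1,3-dicarbonyl dinucleophile. The unit Me–C4, MeO–C5, OCH2–C6 is 4-methoxy-5-methylfuran-3(2H)-one in masked form, with the ring oxygen becoming the CH2OH oxygen.
Forward: ring A is bought as 2',6'-dimethoxyacetophenone. Claisen condensation and two silylations give the diene, and O-methylation gives the furanone. Their TiCl4 cyclocondensation builds ring B (the only ring made) and frees the CH2OH group, and selective acetylation ends the route.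
Stereochemistry: the target has no stereocentre. Only a transient alkene geometry and two transient centres occur, and all are erased on aromatisation.

Key step: step 5

Remark on the chemistry: the mono-silyl enol ether of the diketone may form as a mixture of regio- and geometric isomers, all of which converge on the same diene in the second silylation, so one isomer is drawn; the hydroxymethyl benzophenone may equilibrate with its cyclic lactol and is drawn in the open form.

**Step 1**
Reactants: 1 2',6'-dimethoxyacetophenone; 2 ethyl acetate
Product: 3 1-(2,6-dimethoxyphenyl)butane-1,3-dione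
Conditions: NaH, EtOAc (excess), THF, reflux; then aq HCl
Reagents that add atoms: none
Why: Crossed Claisen condensation in which the methyl ketone enolate is acylated by ethyl acetate and the equilibrium is pulled forward by deprotonation of the 1,3-diketone, while the twisted, hindered aryl ketone carbonyl is a poor electrophile, so self-condensation of 1 is not expected.

**Step 2**
Reactants: 3 1-(2,6-dimethoxyphenyl)butane-1,3-dione
Product: 4 (Z)-1-(2,6-dimethoxyphenyl)-3-(trimethylsilyloxy)but-2-en-1-one
Conditions: Me3SiCl, NEt3, toluene, 20 °C
Reagents that add atoms: chlorotrimethylsilane, C[Si](C)(C)Cl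
Why: O-silylation of the strongly enolised 1,3-diketone with Me3SiCl and NEt3, the standard entry to 3-silyloxy-2-en-1-ones, should take place at the less hindered acetyl-side oxygen and needs no strong base.

**Step 3**
Reactants: 4 (Z)-1-(2,6-dimethoxyphenyl)-3-(trimethylsilyloxy)but-2-en-1-one
Product: 5 (Z)-1-(2,6-dimethoxyphenyl)-1,3-bis(trimethylsilyloxy)buta-1,3-diene
Conditions: LiN(iPr)2, THF, −78 °C; then Me3SiCl, −78 → 20 °C
Reagents that add atoms: chlorotrimethylsilane, C[Si](C)(C)Cl
Why: Kinetic deprotonation of the terminal methyl group (the gamma position of the vinylogous silyl ester) by LiN(iPr)2 and O-silylation of the dienolate is the established second stage in making 1,3-bis(silyl enol ethers), and the moisture-sensitive diene would be freed from LiCl by filtration under argon and used without chromatography.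

**Step 4**
Reactants: 6 4-hydroxy-5-methylfuran-3(2H)-one
Product: 7 4-methoxy-5-methylfuran-3(2H)-one
Conditions: Me2SO4, K2CO3, acetone, reflux, under argon
Reagents that add atoms: dimethyl sulfate, COS(=O)(=O)OC
Why: Williamson-type O-methylation of the acidic, reductone-like enol hydroxyl with the hard electrophile dimethyl sulfate and a carbonate base, as practised on the 2,5-dimethyl homologue, should give the enol ether, since carbonate is too weak to enolise the C2 methylene.

**Step 5**
Reactants: 5 (Z)-1-(2,6-dimethoxyphenyl)-1,3-bis(trimethylsilyloxy)buta-1,3-diene; 7 4-methoxy-5-methylfuran-3(2H)-one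
Product: 10 (2,6-dimethoxyphenyl)[6-hydroxy-2-(hydroxymethyl)-3-methoxy-4-methylphenyl]methanone (deacetyl preacredinone A), via open-chain enetrione 8 (not isolated), via cyclohexenone aldol adduct 9 (not isolated)
Conditions: TiCl4 (1.1 equiv), CH2Cl2, −78 → 20 °C; then aq NaHCO3
Reagents that add atoms: none
Why: TiCl4 binds the carbonyl of 7 (assisted by the neighbouring methoxy oxygen) and turns the vinylogous ester into an oxocarbenium ion that is electrophilic only at the methyl-bearing ring carbon, where the terminal carbon of 5 adds (Mukaiyama–Michael, new C3–C4 bond); the resulting titanium enolate expels the ring oxygen (retro-oxa-Michael), which opens the furanone to 8 and releases the CH2O group. The central carbon of the 1,3-dicarbonyl unit of 8 then adds to the former furanone ketone (new C1–C6 bond) to give 9, and loss of water and enolisation of the C2 carbonyl aromatise ring B. The closest known reaction types are the TiCl4-mediated formal (3+3) cyclocondensation of 1,3-bis(silyloxy)buta-1,3-dienes with 3-alkoxy- and 3-silyloxy-2-en-1-ones to salicylates and 2-acylphenols, and the Michael/retro-Michael/aldol domino of such dienes with chromones to 2-hydroxybenzophenones, in which a ring oxygen is likewise the leaving group. Ring B, the only ring formed, closes by a 6-exo-trig intramolecular aldol addition followed by dehydration. No stereocentre remains in 10, because the two centres of 9 vanish on aromatisation and the alkene geometry of 8 can equilibrate by reversible re-addition of the alkoxide, so the cyclisation-competent E isomer is drained. The step needs regioselectivity (C3 to C4 and C1 to C6, not the crossed pairing), which is secured by the single conjugate position of 7 and the higher nucleophilicity of the terminal diene carbon, while the C2 hydroxyl stems from the diene oxygen and is thereby distinct from the three methyl ethers.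

**Step 6**
Reactants: 10 (2,6-dimethoxyphenyl)[6-hydroxy-2-(hydroxymethyl)-3-methoxy-4-methylphenyl]methanone
Product: 11 preacredinone A, [2-(2,6-dimethoxybenzoyl)-3-hydroxy-6-methoxy-5-methylphenyl]methyl acetate
Conditions: Ac2O (1.1 equiv), pyridine, CH2Cl2, 0 °C
Reagents that add atoms: acetic anhydride, CC(=O)OC(C)=O
Why: Chemoselective acetylation (nucleophilic acyl substitution) of the primary benzylic alcohol, because the C2 phenol is held in a hydrogen bond to the benzophenone carbonyl and is flanked by the aroyl group, so that one equivalent of Ac2O in pyridine without DMAP should leave it untouched.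

**Compound list**
1 | 2',6'-dimethoxyacetophenone | COc1cccc(OC)c1C(C)=O | starting material
2 | ethyl acetate | CCOC(C)=O | starting material
3 | 1-(2,6-dimethoxyphenyl)butane-1,3-dione | COc1cccc(OC)c1C(=O)CC(C)=O | intermediate
4 | (Z)-1-(2,6-dimethoxyphenyl)-3-(trimethylsilyloxy)but-2-en-1-one | COc1cccc(OC)c1C(=O)/C=C(/C)O[Si](C)(C)C | intermediate
5 | (Z)-1-(2,6-dimethoxyphenyl)-1,3-bis(trimethylsilyloxy)buta-1,3-diene | COc1cccc(OC)c1/C(O[Si](C)(C)C)=C/C(=C)O[Si](C)(C)C | intermediate
6 | 4-hydroxy-5-methylfuran-3(2H)-one | CC1=C(O)C(=O)CO1 | starting material
7 | 4-methoxy-5-methylfuran-3(2H)-one | COC1=C(C)OCC1=O | intermediate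
8 | (E)-1-(2,6-dimethoxyphenyl)-8-hydroxy-6-methoxy-5-methyloct-5-ene-1,3,7-trione (present as its titanium enolate and alkoxide; neutral form shown) | COc1cccc(OC)c1C(=O)CC(=O)C/C(C)=C(/OC)C(=O)CO | intermediate (not isolated)
9 | 2-(2,6-dimethoxybenzoyl)-3-hydroxy-3-(hydroxymethyl)-4-methoxy-5-methylcyclohex-4-en-1-one (transient mixture of diastereomers, both centres lost on aromatisation; neutral form shown) | COc1cccc(OC)c1C(=O)C1C(=O)CC(C)=C(OC)C1(O)CO | intermediate (not isolated)
10 | (2,6-dimethoxyphenyl)[6-hydroxy-2-(hydroxymethyl)-3-methoxy-4-methylphenyl]methanone (deacetyl preacredinone A) | COc1cccc(OC)c1C(=O)c1c(O)cc(C)c(OC)c1CO | intermediate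
11 | preacredinone A, [2-(2,6-dimethoxybenzoyl)-3-hydroxy-6-methoxy-5-methylphenyl]methyl acetate | COc1cccc(OC)c1C(=O)c1c(O)cc(C)c(OC)c1COC(C)=O | target

**Totals**
Total step count: 6.
Longest linear sequence: 5 steps (steps 1, 2, 3, 5, 6); the furanone arm joins after one step.

**Steps most likely to fail**

1. Step 5.
   - What may go wrong: loss of the silyl groups from 5 by adventitious acid before C–C bond formation; slow conjugate addition at the fully substituted, methoxy-flanked ring carbon of 7; stalling of the aldol closure next to the bulky, twisted 2,6-dimethoxybenzoyl group; chelation-driven O-demethylation of that group by TiCl4.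
   - Fallback, setting out from 7 and coming back at 10: the same (3+3) cyclocondensation on 7 is run with the unhindered 1,3-bis(silyl enol ether) of methyl acetoacetate, 1-methoxy-1,3-bis(trimethylsilyloxy)buta-1,3-diene (a purchased reagent; TiCl4, CH2Cl2, −78 → 20 °C). This should give methyl 6-hydroxy-2-(hydroxymethyl)-3-methoxy-4-methylbenzoate F1. F1 should lactonise on acidic work-up, or with catalytic TsOH in toluene, to 7-hydroxy-4-methoxy-5-methylisobenzofuran-1(3H)-one F2. Silylation (TBSCl, imidazole, DMF) would give 7-(tert-butyldimethylsilyloxy)-4-methoxy-5-methylisobenzofuran-1(3H)-one F3. Addition of 2,6-dimethoxyphenyllithium (from 1,3-dimethoxybenzene and n-BuLi, THF, 0 °C) at −78 °C should stop at the lactol alkoxide and give, after work-up, [6-(tert-butyldimethylsilyloxy)-2-(hydroxymethyl)-3-methoxy-4-methylphenyl](2,6-dimethoxyphenyl)methanone F4. TBAF in THF at 0 °C then returns to 10. The diaryl ketone is thus made by acylation of an aryllithium with a lactone and never meets the Lewis acid.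

2. Step 4.
   - What may go wrong: under carbonate the enolate of this reductone-like enol may equilibrate with its 2-methyl tautomer or degrade by oxidation and self-condensation, so that O-methylation is accompanied by the isomeric ether, by C-methylation and by tar; the small, volatile product may also be lost on isolation.
   - Fallback, setting out from 6 and coming back at 10: the enol is capped without enolate alkylation (TBSCl, imidazole, DMF) as 4-(tert-butyldimethylsilyloxy)-5-methylfuran-3(2H)-one F5. The TiCl4 cyclocondensation of step 5 with diene 5 should then give [3-(tert-butyldimethylsilyloxy)-6-hydroxy-2-(hydroxymethyl)-4-methylphenyl](2,6-dimethoxyphenyl)methanone F6. Desilylative methylation of the C5 aryl silyl ether (CsF, MeI, DMF, 0 → 20 °C, argon) places the methyl group on the non-chelated phenoxide only and leaves the chelated C2 phenol and the alcohol untouched, which returns to 10.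

3. Step 6.
   - What may go wrong: competing acylation of the hydrogen-bonded phenol, reaction through the cyclic lactol tautomer, or incomplete conversion of the di-ortho-substituted benzylic alcohol when only one equivalent of anhydride is used.
   - Fallback, setting out from 10 and coming back at 11: both hydroxyls are acetylated on purpose (excess Ac2O, pyridine, DMAP, CH2Cl2, 20 °C) to [3-acetoxy-2-(2,6-dimethoxybenzoyl)-6-methoxy-5-methylphenyl]methyl acetate F7. The far more electrophilic aryl acetate is then cleaved selectively by aminolysis (pyrrolidine, 1.1 equiv, CH2Cl2, 0 °C), which leaves the alkyl acetate in place and gives 11.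

**Further compounds**
F1 | step 5 | methyl 6-hydroxy-2-(hydroxymethyl)-3-methoxy-4-methylbenzoate | COC(=O)c1c(O)cc(C)c(OC)c1CO
F2 | step 5 | 7-hydroxy-4-methoxy-5-methylisobenzofuran-1(3H)-one | COc1c(C)cc(O)c2c1COC2=O
F3 | step 5 | 7-(tert-butyldimethylsilyloxy)-4-methoxy-5-methylisobenzofuran-1(3H)-one | COc1c(C)cc(O[Si](C)(C)C(C)(C)C)c2c1COC2=O
F4 | step 5 | [6-(tert-butyldimethylsilyloxy)-2-(hydroxymethyl)-3-methoxy-4-methylphenyl](2,6-dimethoxyphenyl)methanone | COc1cccc(OC)c1C(=O)c1c(O[Si](C)(C)C(C)(C)C)cc(C)c(OC)c1CO
F5 | step 4 | 4-(tert-butyldimethylsilyloxy)-5-methylfuran-3(2H)-one | CC1=C(O[Si](C)(C)C(C)(C)C)C(=O)CO1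
F6 | step 4 | [3-(tert-butyldimethylsilyloxy)-6-hydroxy-2-(hydroxymethyl)-4-methylphenyl](2,6-dimethoxyphenyl)methanone | COc1cccc(OC)c1C(=O)c1c(O)cc(C)c(O[Si](C)(C)C(C)(C)C)c1CO
F7 | step 6 | [3-acetoxy-2-(2,6-dimethoxybenzoyl)-6-methoxy-5-methylphenyl]methyl acetate | COc1cccc(OC)c1C(=O)c1c(OC(C)=O)cc(C)c(OC)c1COC(C)=O
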